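The data are simulated with made-up constants; the scatter is artificial.

**Amounts first.** The west run holds twice the starting material of the north run at the same reagent and catalyst, so set these two side by side. Read the flasks and the questions:

common to all: free catalyst 15.0 mM

| flask | starting material | reagent | time |
|---|---|---|---|
| west | 300 mM | 600 mM |  |
| south-west | 150 mM | 450 mM |  |
| north | 150 mM | 600 mM |  |
| north-west | 750 mM | 1500 mM | 20 min |

| run | time / min | [starting material] / mM |
|---|---|---|
| west run | 0.80 | 288.0 |
| west run | 1.5 | 277.3 |
| west run | 2.9 | 266.5 |
| west run | 5.5 | 244.7 |
| west run | 11 | 201.5 |
| west run | 20 | 137.0 |
| south-west run | 0.80 | 142.7 |
| south-west run | 1.5 | 137.9 |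
| south-west run | 2.9 | 127.4 |
| south-west run | 5.5 | 112.0 |
| south-west run | 11 | 86.6 |
| south-west run | 20 | 52.3 |
| north run | 0.80 | 146.5 |
| north run | 1.5 | 140.4 |
| north run | 2.9 | 130.3 |
| north run | 5.5 | 116.4 |
| north run | 11 | 86.3 |
| north run | 20 | 49.4 |

(scatter of a reading: 2 mM)

1. reaction order in [reagent] at the outset, round the charge of the west run, defined at two percent of the starting material turned into target
2. reaction order in [starting material] at the outset, round the charge of the west run, defined at two percent of the starting material turned into target (one fixed amount of target, the same in the runs compared)
3. the south-west run starts with 150 mM less of starting material and of reagent than the west run, and with no target. Compared where both hold the same amount of starting material, once fifteen percent of what the south-west run was charged with has turned into target, is the south-west run faster, slower or alike (within a tenth)?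
4. starting material in the north-west run at 20 min, as a share of the starting material charged

- Overall: starting material + reagent -> target, with free catalyst as catalyst.
- Constant volume, constant temperature.
- What is held in complexes is read along with the free species.
- An order is taken over about fifteen percent of the charge, up and down.

**Bench rule.** Try the first-order rule: the same share goes in the same time, whatever the charge. At 20 min the west run keeps 45.7% of its charge, so the rule would leave that share in the north-west run. But the north run keeps 32.9%, less than the west run, so the rule already fails between these two charges.

**Two slopes.** Draw each line from the second reading to the fifth. The west run falls 7.98 mM min⁻¹ around 239 mM, and the north run falls 5.69 mM min⁻¹ around 113 mM. Put these readings into rate = V[starting material]/(K + [starting material]). They give, as readings that carry the scatter, a half-way amount K of 135 mM and a ceiling rate V, the field's Vmax, the rate that this curve approaches at large [starting material], of 12.5 mM min⁻¹.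

**The border.** Divide charge by K. The north run stands at 1.11 and the north-west run at 5.55, so at its charge the north-west run sits on this curve at 84.7% of the ceiling, where a first-order line does not describe the curve. Reagent is left out of the curve: going from 450 mM to 600 mM moves the last reading by 2.90 mM, against a scatter of 2 mM.

**My reckoning.** Watch the first minutes. The west line, run back to zero time, stands 10.7 mM below the charge, and I add that west reading to the north-west run as an estimated early drop. The curve gives 10.6 mM min⁻¹ at the north-west charge. At the amount reached midway it gives 10.3 mM min⁻¹. Over 20 min that leaves 71.1% in the north-west run.

**The forecast.** It gives 0.25 for reagent, 0.35 for starting material, alike for the comparison, and 65% left, which is lower than my figure. Its ground: “This points to saturation”.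

**The flask.** It gives 0.0084, 0.43, alike and 70.6%. Where target amounts to two percent of the west charge, the north run goes at 0.70 of the west rate.

    free catalyst + starting material → catalyst-substrate complex (53.82 M⁻¹ min⁻¹)
    catalyst-substrate complex + reagent → loaded catalyst (66.00 M⁻¹ min⁻¹)
    loaded catalyst → target + free catalyst (0.7560 min⁻¹)
    2 free catalyst ⇌ resting dimer, settled at all times (3820 M⁻¹)

**Ceiling again.** The north-west run lost 221 mM. With the early drop read from the west run taken off, that is on average 10.5 mM min⁻¹, or 84.0% of the ceiling read from the west and north runs. For the south-west run, which gave no slope to the curve, (half the charge + K ln(2))/V gives 13.5 min, and target reaches half its charge later, at 14.8 min.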